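**Retrosynthetic overview**
- The angelate at C1 is put on last. The C1 alcohol comes from Luche reduction of a ring enone that is unmasked from a dimethyl ketal, and both acetates come from one diol.
- The C9 carbinol comes from a prenyl ketone (methyl ester plus 2-methylprop-1-enyl Grignard by way of a Weinreb amide). The C4 and C9 carbinols are each set by oxazaborole-catalysed reduction.
- Key disconnection C6–C7: the carbene-generated homoenolate of (E)-but-2-enal (nucleophilic at its β-carbon, C7) adds to the enone β-carbon (C6) of 4,4-dimethoxy-2-methylcyclohexa-2,5-dien-1-one. Both carbons are natively electrophilic, and the step sets C6 and C7 together.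
- No ring is formed: the only ring is the carbocycle of 4-methoxy-2-methylphenol, dearomatised in the first step.

Atom labels: ring C1 (angelate carbon), C2=C3 (methyl on C3), C4 (OAc), C5, C6; side chain C7 (CH–CH3), C8, C9 (OAc), C10=C11.

Assumption: the sense of induction of the chiral triazolium salt in step 2 (and of the ligands named in the fallbacks) is assigned by analogy; if the opposite sense is found, the antipodal salt or ligand is used.

**Route**

Step 1
Reactants: 1 4-methoxy-2-methylphenol
Product: 2 4,4-dimethoxy-2-methylcyclohexa-2,5-dien-1-one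
Conditions: PhI(OAc)2 (1.1 equiv), MeOH, 0 °C to 23 °C
Reagents that add atoms: methanol, CO
Why: Hypervalent-iodine oxidative dearomatisation of a para-methoxyphenol in methanol (quinone monoketal formation) is a standard, high-yielding reaction, and no stereocentre is formed.

Step 2
Reactants: 2 4,4-dimethoxy-2-methylcyclohexa-2,5-dien-1-one; 3 (E)-but-2-enal
Product: 4 methyl (3R)-3-[(1S)-2,2-dimethoxy-4-methyl-5-oxocyclohex-3-en-1-yl]butanoate
Conditions: (5aS,10bR)-2-(2,4,6-trimethylphenyl)-5a,10b-dihydro-4H,6H-indeno[2,1-b][1,2,4]triazolo[4,3-d][1,4]oxazin-2-ium chloride (10 mol%), NaOAc (20 mol%), MeOH (5 equiv), THF, 23 °C, 3 (2.5 equiv) added over 6 h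
Reagents that add atoms: methanol, CO
Why: Proposed new method: the triazolylidene turns 3 into its extended Breslow intermediate (a homoenolate, nucleophilic at the β-carbon that becomes C7), which adds to the unsubstituted, ketal-activated enone β-carbon of 2 (C6) either directly or by carbonyl addition and oxy-Cope shift, and methanol then frees the catalyst from the acyl azolium as the methyl ester; the aminoindanol backbone shields one face of the homoenolate (C7 = R) and the enone is approached in the staggered orientation that keeps the C7 methyl away from the ketal methoxy groups (C6 = S); the closest known reaction type is the carbene-catalysed homoenolate Michael addition of enals to chalcones and nitroalkenes in alcohols, which gives acyclic esters with two new adjacent stereocentres.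

Step 3
Reactants: 4 methyl (3R)-3-[(1S)-2,2-dimethoxy-4-methyl-5-oxocyclohex-3-en-1-yl]butanoate
Product: 5 methyl (3R)-3-[(1S,5R)-5-hydroxy-2,2-dimethoxy-4-methylcyclohex-3-en-1-yl]butanoate
Conditions: (3aS)-1-methyl-3,3-diphenyltetrahydro-1H,3H-pyrrolo[1,2-c][1,3,2]oxazaborole (20 mol%), catecholborane (1.5 equiv), toluene, −78 °C; MeOH, aq NaHCO3
Reagents that add atoms: none
Why: Corey–Bakshi–Shibata reduction, in which the oxazaborole binds the ring ketone with the 2-methylvinyl arm as the large group and the CH2 arm as the small group and delivers hydride to the face that gives the (R)-carbinol at C4 (1,2-reduction only), the catalyst having to override the ring bias, while ester and ketal are inert at −78 °C.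

Step 4
Reactants: 5 methyl (3R)-3-[(1S,5R)-5-hydroxy-2,2-dimethoxy-4-methylcyclohex-3-en-1-yl]butanoate; 6 2-methylprop-1-en-1-ylmagnesium bromide
Product: 8 (6R)-6-[(1S,5R)-5-hydroxy-2,2-dimethoxy-4-methylcyclohex-3-en-1-yl]-2-methylhept-2-en-4-one, via Weinreb amide 7 (not isolated)
Conditions: MeNHOMe·HCl (1.6 equiv), iPrMgCl (4.5 equiv), THF, −20 °C; then 6 (3 equiv), −20 to 0 °C; aq NH4Cl
Reagents that add atoms: none
Why: One-pot Weinreb ketone synthesis, in which the chloromagnesium amide made from MeNHOMe·HCl and iPrMgCl converts the methyl ester into amide 7, whose stable magnesium chelate accepts exactly one alkenyl Grignard and releases the enone only on work-up; the C4 alkoxide is a spectator and no stereocentre is touched.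

Step 5
Reactants: 8 (6R)-6-[(1S,5R)-5-hydroxy-2,2-dimethoxy-4-methylcyclohex-3-en-1-yl]-2-methylhept-2-en-4-one
Product: 9 (4R,6R)-6-[(1S,5R)-5-hydroxy-2,2-dimethoxy-4-methylcyclohex-3-en-1-yl]-2-methylhept-2-en-4-ol
Conditions: (3aS)-1-methyl-3,3-diphenyltetrahydro-1H,3H-pyrrolo[1,2-c][1,3,2]oxazaborole (20 mol%), catecholborane (3 equiv), toluene, −78 °C; MeOH, aq NaHCO3
Reagents that add atoms: none
Why: Corey–Bakshi–Shibata reduction of an alkenyl alkyl ketone, with the 2-methylprop-1-enyl group as the large and the CH2 group as the small substituent (as in prostaglandin enone reductions), gives the (R)-allylic alcohol at C9 under catalyst control, the free C4 hydroxyl only consuming borane.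

Step 6
Reactants: 9 (4R,6R)-6-[(1S,5R)-5-hydroxy-2,2-dimethoxy-4-methylcyclohex-3-en-1-yl]-2-methylhept-2-en-4-ol
Product: 10 (1R,5S)-5-[(2R,4R)-4-(acetyloxy)-6-methylhept-5-en-2-yl]-4,4-dimethoxy-2-methylcyclohex-2-en-1-yl acetate
Conditions: Ac2O (4 equiv), pyridine, 4-(dimethylamino)pyridine (10 mol%), CH2Cl2, 0 to 23 °C
Reagents that add atoms: acetic anhydride, CC(=O)OC(C)=O
Why: Nucleophile-catalysed acylation of the two secondary allylic alcohols installs both acetates in one operation with retention at C4 and C9, and the basic medium leaves the ketal intact.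

Step 7
Reactants: 10 (1R,5S)-5-[(2R,4R)-4-(acetyloxy)-6-methylhept-5-en-2-yl]-4,4-dimethoxy-2-methylcyclohex-2-en-1-yl acetate
Product: 11 (1R,5S)-5-[(2R,4R)-4-(acetyloxy)-6-methylhept-5-en-2-yl]-2-methyl-4-oxocyclohex-2-en-1-yl acetate
Conditions: pyridinium 4-methylbenzenesulfonate (20 mol%), acetone/H2O 10:1, 23 °C
Reagents that add atoms: water, O
Why: Mild acid-catalysed hydrolysis of the allylic dimethyl ketal gives the C1 enone without ionising the allylic acetates or epimerising C6, and because C4 is already an acetate no ene-dione (hydroquinone tautomer) can arise.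

Step 8
Reactants: 11 (1R,5S)-5-[(2R,4R)-4-(acetyloxy)-6-methylhept-5-en-2-yl]-2-methyl-4-oxocyclohex-2-en-1-yl acetate
Product: 12 (1R,4S,5S)-5-[(2R,4R)-4-(acetyloxy)-6-methylhept-5-en-2-yl]-4-hydroxy-2-methylcyclohex-2-en-1-yl acetate
Conditions: NaBH4 (1.1 equiv), CeCl3·7H2O (1.2 equiv), MeOH, −78 °C
Reagents that add atoms: none
Why: Luche reduction is 1,2-selective, and axial hydride attack on the half-chair with the C6 side chain equatorial and the C4 acetate pseudoaxial gives the pseudoequatorial C1 alcohol, trans to the side chain and cis to the C4 acetate (C1 = S).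

Step 9
Reactants: 12 (1R,4S,5S)-5-[(2R,4R)-4-(acetyloxy)-6-methylhept-5-en-2-yl]-4-hydroxy-2-methylcyclohex-2-en-1-yl acetate; 13 (2Z)-2-methylbut-2-enoic acid (angelic acid)
Product: 15 (1S,4R,6S)-4-(acetyloxy)-6-[(2R,4R)-4-(acetyloxy)-6-methylhept-5-en-2-yl]-3-methylcyclohex-2-en-1-yl (2Z)-2-methylbut-2-enoate, via mixed anhydride 14 (not isolated)
Conditions: 13 (3 equiv), 2,4,6-trichlorobenzoyl chloride (3 equiv), Et3N (3.5 equiv), toluene, 23 °C, 2 h; then 12, 80 °C
Reagents that add atoms: none
Why: Yamaguchi-type esterification through the preformed mixed anhydride, run without a nucleophilic pyridine catalyst, acylates the C1 alcohol with retention and avoids the base-induced Z-to-E isomerisation of the angelate to the tiglate.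

**Compound list**
1 | 4-methoxy-2-methylphenol | COc1ccc(O)c(C)c1 | starting material
2 | 4,4-dimethoxy-2-methylcyclohexa-2,5-dien-1-one | COC1(OC)C=CC(=O)C(C)=C1 | intermediate
3 | (E)-but-2-enal | C/C=C/C=O | starting material
4 | methyl (3R)-3-[(1S)-2,2-dimethoxy-4-methyl-5-oxocyclohex-3-en-1-yl]butanoate | COC1(OC)C=C(C)C(=O)C[C@H]1[C@H](C)CC(=O)OC | intermediate
5 | methyl (3R)-3-[(1S,5R)-5-hydroxy-2,2-dimethoxy-4-methylcyclohex-3-en-1-yl]butanoate | COC1(OC)C=C(C)[C@H](O)C[C@H]1[C@H](C)CC(=O)OC | intermediate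
6 | 2-methylprop-1-en-1-ylmagnesium bromide | CC(C)=C[Mg]Br | starting material
7 | (3R)-3-[(1S,5R)-5-hydroxy-2,2-dimethoxy-4-methylcyclohex-3-en-1-yl]-N-methoxy-N-methylbutanamide | COC1(OC)C=C(C)[C@H](O)C[C@H]1[C@H](C)CC(=O)N(C)OC | intermediate
8 | (6R)-6-[(1S,5R)-5-hydroxy-2,2-dimethoxy-4-methylcyclohex-3-en-1-yl]-2-methylhept-2-en-4-one | COC1(OC)C=C(C)[C@H](O)C[C@H]1[C@H](C)CC(=O)C=C(C)C | intermediate
9 | (4R,6R)-6-[(1S,5R)-5-hydroxy-2,2-dimethoxy-4-methylcyclohex-3-en-1-yl]-2-methylhept-2-en-4-ol | COC1(OC)C=C(C)[C@H](O)C[C@H]1[C@H](C)C[C@H](C=C(C)C)O | intermediate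
10 | (1R,5S)-5-[(2R,4R)-4-(acetyloxy)-6-methylhept-5-en-2-yl]-4,4-dimethoxy-2-methylcyclohex-2-en-1-yl acetate | COC1(OC)C=C(C)[C@H](OC(C)=O)C[C@H]1[C@H](C)C[C@H](C=C(C)C)OC(C)=O | intermediate
11 | (1R,5S)-5-[(2R,4R)-4-(acetyloxy)-6-methylhept-5-en-2-yl]-2-methyl-4-oxocyclohex-2-en-1-yl acetate | O=C1C=C(C)[C@H](OC(C)=O)C[C@H]1[C@H](C)C[C@H](C=C(C)C)OC(C)=O | intermediate
12 | (1R,4S,5S)-5-[(2R,4R)-4-(acetyloxy)-6-methylhept-5-en-2-yl]-4-hydroxy-2-methylcyclohex-2-en-1-yl acetate | O[C@@H]1C=C(C)[C@H](OC(C)=O)C[C@H]1[C@H](C)C[C@H](C=C(C)C)OC(C)=O | intermediate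
13 | (2Z)-2-methylbut-2-enoic acid (angelic acid) | C/C=C(/C)C(=O)O | starting material
14 | (2Z)-2-methylbut-2-enoic 2,4,6-trichlorobenzoic anhydride | C/C=C(/C)C(=O)OC(=O)c1c(Cl)cc(Cl)cc1Cl | intermediate
15 | (1S,4R,6S)-4-(acetyloxy)-6-[(2R,4R)-4-(acetyloxy)-6-methylhept-5-en-2-yl]-3-methylcyclohex-2-en-1-yl (2Z)-2-methylbut-2-enoate | C/C=C(/C)C(=O)O[C@@H]1C=C(C)[C@H](OC(C)=O)C[C@H]1[C@H](C)C[C@H](C=C(C)C)OC(C)=O | target

**Totals**
Total step count: 9. Longest linear sequence: 9 steps (from 1).

**Steps most likely to fail, with fallbacks**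

Step 2 (the homoenolate addition to the quinone monoketal is unprecedented; risks are β-protonation of the homoenolate to methyl butanoate, self-condensation of 3, and the wrong relative configuration at C6/C7). The fallback sets out from 2 and comes back at 5. It replaces the catalytic homoenolate by a β-boryl enoate and sets C7 afterwards by asymmetric reduction. Copper-catalysed syn-borylation of methyl but-2-ynoate (CuCl, NaOtBu, 4,5-bis(diphenylphosphino)-9,9-dimethylxanthene, bis(pinacolato)diboron, MeOH, THF) gives methyl (2Z)-3-(4,4,5,5-tetramethyl-1,3,2-dioxaborolan-2-yl)but-2-enoate F1. Rhodium-catalysed asymmetric conjugate addition of F1 to 2 ([RhCl(C2H4)2]2, (S)-2,2'-bis(diphenylphosphino)-1,1'-binaphthyl, Et3N, dioxane/H2O, 40 °C; the same reaction type is known for alkenylboron reagents and quinone monoketals) sets C6 and gives methyl (2E)-3-[(1S)-2,2-dimethoxy-4-methyl-5-oxocyclohex-3-en-1-yl]but-2-enoate F2. Oxazaborole-catalysed reduction of the ring ketone under the conditions of step 3 gives methyl (2E)-3-[(1S,5R)-5-hydroxy-2,2-dimethoxy-4-methylcyclohex-3-en-1-yl]but-2-enoate F3. Ligand-controlled copper hydride conjugate reduction of the β,β-disubstituted enoate (Cu(OAc)2·H2O, enantiopure 2,2'-bis(di-4-tolylphosphino)-1,1'-binaphthyl, polymethylhydrosiloxane, tBuOH, toluene, 0 °C; fluoride work-up) then sets C7 and gives 5.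

Step 3 (a small hydride would follow the ring bias to the 1,3-cis alcohol, so the catalyst works in the mismatched sense and selectivity may erode). The fallback sets out from 4 and comes back at 5. It uses the substrate bias on purpose and then inverts. Luche reduction of 4 (NaBH4, CeCl3·7H2O, MeOH, −78 °C) gives methyl (3R)-3-[(1S,5S)-5-hydroxy-2,2-dimethoxy-4-methylcyclohex-3-en-1-yl]butanoate F4. Mitsunobu inversion (4-nitrobenzoic acid, PPh3, diisopropyl azodicarboxylate, THF, 0 °C) gives (1R,5S)-4,4-dimethoxy-5-[(2R)-4-methoxy-4-oxobutan-2-yl]-2-methylcyclohex-2-en-1-yl 4-nitrobenzoate F5. Methanolysis (K2CO3, MeOH, 0 °C) cleaves only the nitrobenzoate and gives 5.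

Step 9 (a hindered secondary allylic alcohol next to the branched C6, and the angelate can isomerise to the tiglate under forcing acylation). The fallback sets out from 12 and comes back at 15. It builds the Z double bond on the substrate instead of transferring it. Carbodiimide esterification of 12 with 2-[bis(2,2,2-trifluoroethoxy)phosphoryl]propanoic acid (N,N'-dicyclohexylcarbodiimide, 4-(dimethylamino)pyridine, CH2Cl2) gives (1S,4R,6S)-4-(acetyloxy)-6-[(2R,4R)-4-(acetyloxy)-6-methylhept-5-en-2-yl]-3-methylcyclohex-2-en-1-yl 2-[bis(2,2,2-trifluoroethoxy)phosphoryl]propanoate F6 (both epimers at the phosphonate carbon). Still–Gennari olefination of F6 with acetaldehyde (KN(SiMe3)2, 18-crown-6, THF, −78 °C) gives the Z-configured ester 15; the phosphonate C–H is far more acidic than the acetate C–H, so the acetates are not enolised.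

**Further compounds**
F1 | step 2 | methyl (2Z)-3-(4,4,5,5-tetramethyl-1,3,2-dioxaborolan-2-yl)but-2-enoate | COC(=O)/C=C(\C)B1OC(C)(C)C(C)(C)O1
F2 | step 2 | methyl (2E)-3-[(1S)-2,2-dimethoxy-4-methyl-5-oxocyclohex-3-en-1-yl]but-2-enoate | COC1(OC)C=C(C)C(=O)C[C@H]1/C(C)=C/C(=O)OC
F3 | step 2 | methyl (2E)-3-[(1S,5R)-5-hydroxy-2,2-dimethoxy-4-methylcyclohex-3-en-1-yl]but-2-enoate | COC1(OC)C=C(C)[C@H](O)C[C@H]1/C(C)=C/C(=O)OC
F4 | step 3 | methyl (3R)-3-[(1S,5S)-5-hydroxy-2,2-dimethoxy-4-methylcyclohex-3-en-1-yl]butanoate | COC1(OC)C=C(C)[C@@H](O)C[C@H]1[C@H](C)CC(=O)OC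
F5 | step 3 | (1R,5S)-4,4-dimethoxy-5-[(2R)-4-methoxy-4-oxobutan-2-yl]-2-methylcyclohex-2-en-1-yl 4-nitrobenzoate | COC1(OC)C=C(C)[C@H](OC(=O)c2ccc(cc2)[N+](=O)[O-])C[C@H]1[C@H](C)CC(=O)OC
F6 | step 9 | (1S,4R,6S)-4-(acetyloxy)-6-[(2R,4R)-4-(acetyloxy)-6-methylhept-5-en-2-yl]-3-methylcyclohex-2-en-1-yl 2-[bis(2,2,2-trifluoroethoxy)phosphoryl]propanoate | CC(C(=O)O[C@@H]1C=C(C)[C@H](OC(C)=O)C[C@H]1[C@H](C)C[C@H](C=C(C)C)OC(C)=O)P(=O)(OCC(F)(F)F)OCC(F)(F)F
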